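## Retrosynthetic overview

1. Methyl sarcoate ⇐ oxidation of the C2 carbinol ⇐ E1cB dehydration of a β-hydroxy ketone ⇐ N–O cleavage of a bicyclic isoxazoline.
2. Key step: the 14-membered carbocycle (the only carbocycle) and a temporary isoxazoline form together in an intramolecular nitrile oxide–acrylate [3+2] cycloaddition (C5–C6 bond, oxygen to C4).
3. Seco precursor ⇐ C2–C3 by indium Barbier allylation of a lactol with methyl 2-(bromomethyl)acrylate; C12–C13 by CrCl2/NiCl2 coupling of a (Z)-vinyl iodide with a dialdehyde.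
4. (Z)-Vinyl iodide (C6–C12, carrying 7E and 11Z) ⇐ geranyl acetate by selective ozonolysis and Stork–Zhao olefination.
5. The C1 stereocentre (R) is bought: (R)-(−)-α-phellandrene ⇒ (R)-2-isopropylsuccinaldehyde (C13–C14–C1–C2) by ozonolysis.

Assumption: cembrane numbering is used (C1 = isopropyl-bearing stereocentre; C2, C6, C13 = ketones; C4 = ester-bearing alkene carbon), and centres that are later destroyed (C2, C4, C13 carbinols, lactol carbon, oxime geometry) are carried as mixtures.

## Route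

Step 1
Reactants: 1 geranyl acetate
Product: 2 (2E)-3-methyl-6-oxohex-2-en-1-yl acetate
Conditions: O3 (ca. 1 equiv), pyridine, CH2Cl2, −78 °C
Reagents that add atoms: ozone, [O-][O+]=O
Why: Chemoselective pyridine-mediated reductive ozonolysis, because ozone attacks the electron-rich terminal trisubstituted alkene much faster than the 2,3-alkene deactivated by the allylic acetate, so the 2E alkene (later C7=C8) is kept.

Step 2
Reactants: 2 (2E)-3-methyl-6-oxohex-2-en-1-yl acetate
Product: 3 (2E,6Z)-7-iodo-3-methylocta-2,6-dien-1-yl acetate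
Conditions: ethyltriphenylphosphonium iodide, n-BuLi, THF, 0 °C; I2, −78 °C; NaN(SiMe3)2, −20 °C; then 2, −78 °C
Reagents that add atoms: ethyltriphenylphosphonium iodide, CC[P+](c1ccccc1)(c1ccccc1)c1ccccc1.[I-]; iodine, II
Why: Stork–Zhao–Wittig olefination with the α-iodo ylide gives the trisubstituted vinyl iodide with iodine cis to the chain under kinetic control, which fixes the later 11Z geometry, and the acetate survives the cold conditions.

Step 3
Reactants: 3 (2E,6Z)-7-iodo-3-methylocta-2,6-dien-1-yl acetate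
Product: 4 (2E,6Z)-7-iodo-3-methylocta-2,6-dien-1-ol
Conditions: K2CO3 (cat.), MeOH, 0 °C → rt
Reagents that add atoms: none
Why: Transesterification frees the C6 hydroxyl now, so that no base-labile group has to be removed once the acrylate and the γ-hydroxy ester are in the molecule.

Step 4
Reactants: 5 (R)-(−)-α-phellandrene
Product: 6 (2R)-2-(propan-2-yl)butanedial
Conditions: O3 (2 equiv), pyridine, CH2Cl2, −78 °C; water wash; used at once as crude
Reagents that add atoms: ozone, [O-][O+]=O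
Why: Ozonolysis of both ring alkenes excises the methyl-bearing C2 unit as methylglyoxal and leaves the untouched sp3 centre (the only stereocentre of the target, R) between the two aldehyde carbons C2 and C13, without base that could enolise the branched aldehyde.

Step 5
Reactants: 4 (2E,6Z)-7-iodo-3-methylocta-2,6-dien-1-ol; 6 (2R)-2-(propan-2-yl)butanedial (1.5 equiv)
Product: 9 lactol (3R)-5-[(2Z,6E)-8-hydroxy-6-methylocta-2,6-dien-2-yl]-3-(propan-2-yl)oxolan-2-ol, via alkenylchromium dichloride 7 (not isolated), via open-chain hydroxy aldehyde 8 (not isolated)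
Conditions: CrCl2 (5 equiv), NiCl2 (2 mol %), DMSO/THF, rt; aq. NH4Cl
Reagents that add atoms: none
Why: Nozaki–Hiyama–Kishi coupling in which the alkenylchromium (trivalent chromium) species keeps the Z geometry and adds only to the unhindered CH2–CHO (C13), while the α-isopropyl aldehyde (C2) is much slower and is then masked as the lactol; the new C13 carbinol is uncontrolled and later oxidised.

Step 6
Reactants: 9 lactol (3R)-5-[(2Z,6E)-8-hydroxy-6-methylocta-2,6-dien-2-yl]-3-(propan-2-yl)oxolan-2-ol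
Product: 10 methyl (5R,8Z,12E)-4,7,14-trihydroxy-8,12-dimethyl-2-methylidene-5-(propan-2-yl)tetradeca-8,12-dienoate
Conditions: methyl 2-(bromomethyl)acrylate, indium powder, THF/H2O (1:1), rt
Reagents that add atoms: methyl 2-(bromomethyl)acrylate, C=C(CBr)C(=O)OC
Why: Indium Barbier allylation in water, in which the lactol reacts through its open hydroxy-aldehyde form and takes up C3–C5 as the future dipolarophile without base, so C1 is not epimerised and the new C2 carbinol configuration is irrelevant.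

Step 7
Reactants: 10 methyl (5R,8Z,12E)-4,7,14-trihydroxy-8,12-dimethyl-2-methylidene-5-(propan-2-yl)tetradeca-8,12-dienoate
Product: 11 methyl (5R,8Z,12E)-4-hydroxy-8,12-dimethyl-2-methylidene-7,14-dioxo-5-(propan-2-yl)tetradeca-8,12-dienoate
Conditions: MnO2 (activated, excess), CH2Cl2, rt
Reagents that add atoms: none
Why: Chemoselective allylic oxidation, since MnO2 converts the primary allylic C6 alcohol into the (E)-enal and the secondary allylic C13 alcohol into the (Z)-enone but leaves the non-allylic C2 carbinol alone.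

Step 8
Reactants: 11 methyl (5R,8Z,12E)-4-hydroxy-8,12-dimethyl-2-methylidene-7,14-dioxo-5-(propan-2-yl)tetradeca-8,12-dienoate
Product: 12 methyl (5R,8Z,12E)-4-[(tert-butyldimethylsilyl)oxy]-8,12-dimethyl-2-methylidene-7,14-dioxo-5-(propan-2-yl)tetradeca-8,12-dienoate
Conditions: TBSOTf, 2,6-lutidine, CH2Cl2, −78 °C
Reagents that add atoms: tert-butyldimethylsilyl trifluoromethanesulfonate, CC(C)(C)[Si](C)(C)OS(=O)(=O)C(F)(F)F
Why: Silylation of the single remaining hydroxyl stops lactonisation onto the ester and keeps C3 non-acidic, so the later elimination can only run towards C5.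

Step 9
Reactants: 12 methyl (5R,8Z,12E)-4-[(tert-butyldimethylsilyl)oxy]-8,12-dimethyl-2-methylidene-7,14-dioxo-5-(propan-2-yl)tetradeca-8,12-dienoate
Product: 13 methyl (5R,8Z,12E)-4-[(tert-butyldimethylsilyl)oxy]-14-(hydroxyimino)-8,12-dimethyl-2-methylidene-7-oxo-5-(propan-2-yl)tetradeca-8,12-dienoate
Conditions: NH2OH·HCl (1.1 equiv), pyridine, EtOH, 0 °C
Reagents that add atoms: hydroxylamine hydrochloride, NO.Cl
Why: Oxime condensation, in which the unhindered enal reacts far faster than the hindered conjugated ketone or the 2-substituted acrylate.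

Step 10
Reactants: 13 methyl (5R,8Z,12E)-4-[(tert-butyldimethylsilyl)oxy]-14-(hydroxyimino)-8,12-dimethyl-2-methylidene-7-oxo-5-(propan-2-yl)tetradeca-8,12-dienoate
Product: 16 methyl (2E,6Z,10R)-11-[(tert-butyldimethylsilyl)oxy]-3,7-dimethyl-8-oxo-10-(propan-2-yl)-14-oxa-15-azabicyclo[11.2.1]hexadeca-1(15),2,6-triene-13-carboxylate, via hydroximoyl chloride 14 (not isolated), via nitrile oxide 15 (not isolated)
Conditions: NCS, DMF, rt; then syringe-pump addition (12 h) to Et3N, CH2Cl2, rt, final 1 mM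
Reagents that add atoms: none
Why: Intramolecular nitrile oxide–alkene 1,3-dipolar cycloaddition under high dilution, in which the dipole carbon (C6) bonds to the acrylate CH2 (C5) and oxygen to C4 (the usual 5,5-disubstituted regiochemistry) to close the 14-membered carbocycle; the in-chain alkenes cannot compete because any small ring would hold the E alkene conjugated to the dipole, and the new C4 centre is destroyed later.

Step 11
Reactants: 16 the bicyclic isoxazoline
Product: 18 methyl (4E,8Z,12R)-13-[(tert-butyldimethylsilyl)oxy]-1-hydroxy-5,9-dimethyl-3,10-dioxo-12-(propan-2-yl)cyclotetradeca-4,8-diene-1-carboxylate, via ketimine 17 (not isolated)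
Conditions: Mo(CO)6 (0.6 equiv), MeCN/H2O (15:1), 80 °C
Reagents that add atoms: water, O
Why: Reductive N–O cleavage by zerovalent molybdenum followed by hydrolysis of the imine gives the β-hydroxy ketone and leaves alkenes, ester and silyl ether untouched.

Step 12
Reactants: 18 the β-hydroxy ketone
Product: 20 methyl (1E,4E,8Z,12R)-13-[(tert-butyldimethylsilyl)oxy]-5,9-dimethyl-3,10-dioxo-12-(propan-2-yl)cyclotetradeca-1,4,8-triene-1-carboxylate, via tertiary mesylate 19 (not isolated)
Conditions: MsCl, Et3N, CH2Cl2, 0 °C → rt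
Reagents that add atoms: none
Why: Sulfene mesylation of the tertiary alcohol and E1cB elimination through the C6 enolate, which can only go to C4=C5 because C3 lies next to a silyl ether carbinol, and which gives the more stable E ester (CO2Me trans to the ketone).

Step 13
Reactants: 20 the silyl-protected enone ester
Product: 22 methyl sarcoate, via C2 alcohol 21 (not isolated)
Conditions: HF·pyridine, pyridine, THF, 0 °C → rt; NaHCO3 work-up; crude, then Dess–Martin periodinane, NaHCO3, CH2Cl2, 0 °C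
Reagents that add atoms: none
Why: Fluoride desilylation and buffered Dess–Martin oxidation unveil the C2 ketone last and without base, so C1 (now α to a ketone) is not epimerised and C4=C5 does not migrate, and the lactonisation-prone hydroxy ester is not purified.

## Compound list

1 | geranyl acetate, (2E)-3,7-dimethylocta-2,6-dien-1-yl acetate | CC(C)=CCC/C(C)=C/COC(C)=O | starting material
2 | (2E)-3-methyl-6-oxohex-2-en-1-yl acetate | O=CCC/C(C)=C/COC(C)=O | intermediate
3 | (2E,6Z)-7-iodo-3-methylocta-2,6-dien-1-yl acetate | C/C(I)=C/CC/C(C)=C/COC(C)=O | intermediate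
4 | (2E,6Z)-7-iodo-3-methylocta-2,6-dien-1-ol | C/C(I)=C/CC/C(C)=C/CO | intermediate
5 | (R)-(−)-α-phellandrene, (5R)-2-methyl-5-(propan-2-yl)cyclohexa-1,3-diene | CC1=CC[C@@H](C=C1)C(C)C | starting material
6 | (2R)-2-(propan-2-yl)butanedial | O=CC[C@H](C(C)C)C=O | intermediate
7 | [(2Z,6E)-8-hydroxy-6-methylocta-2,6-dien-2-yl]chromium dichloride | C/C(=C/CC/C(C)=C/CO)[Cr](Cl)Cl | intermediate (not isolated)
8 | (2R,5Z,9E)-4,11-dihydroxy-5,9-dimethyl-2-(propan-2-yl)undeca-5,9-dienal, C4 epimers | O=C[C@@H](C(C)C)CC(O)/C(C)=C\CC/C(C)=C/CO | intermediate (not isolated)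
9 | (3R)-5-[(2Z,6E)-8-hydroxy-6-methylocta-2,6-dien-2-yl]-3-(propan-2-yl)oxolan-2-ol, epimers at C2 and C5 | CC(C)[C@H]1CC(OC1O)/C(C)=C\CC/C(C)=C/CO | intermediate
10 | methyl (5R,8Z,12E)-4,7,14-trihydroxy-8,12-dimethyl-2-methylidene-5-(propan-2-yl)tetradeca-8,12-dienoate, C4/C7 epimers | C=C(CC(O)[C@@H](C(C)C)CC(O)/C(C)=C\CC/C(C)=C/CO)C(=O)OC | intermediate
11 | methyl (5R,8Z,12E)-4-hydroxy-8,12-dimethyl-2-methylidene-7,14-dioxo-5-(propan-2-yl)tetradeca-8,12-dienoate, C4 epimers | C=C(CC(O)[C@@H](C(C)C)CC(=O)/C(C)=C\CC/C(C)=C/C=O)C(=O)OC | intermediate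
12 | methyl (5R,8Z,12E)-4-[(tert-butyldimethylsilyl)oxy]-8,12-dimethyl-2-methylidene-7,14-dioxo-5-(propan-2-yl)tetradeca-8,12-dienoate | C=C(CC(O[Si](C)(C)C(C)(C)C)[C@@H](C(C)C)CC(=O)/C(C)=C\CC/C(C)=C/C=O)C(=O)OC | intermediate
13 | methyl (5R,8Z,12E)-4-[(tert-butyldimethylsilyl)oxy]-14-(hydroxyimino)-8,12-dimethyl-2-methylidene-7-oxo-5-(propan-2-yl)tetradeca-8,12-dienoate | C=C(CC(O[Si](C)(C)C(C)(C)C)[C@@H](C(C)C)CC(=O)/C(C)=C\CC/C(C)=C/C=NO)C(=O)OC | intermediate
14 | hydroximoyl chloride of 13 (C14 bears Cl and =NOH) | C=C(CC(O[Si](C)(C)C(C)(C)C)[C@@H](C(C)C)CC(=O)/C(C)=C\CC/C(C)=C/C(Cl)=NO)C(=O)OC | intermediate (not isolated)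
15 | nitrile oxide of 13 (C14 as C≡N+–O−) | C=C(CC(O[Si](C)(C)C(C)(C)C)[C@@H](C(C)C)CC(=O)/C(C)=C\CC/C(C)=C/C#[N+][O-])C(=O)OC | intermediate (not isolated)
16 | methyl (2E,6Z,10R)-11-[(tert-butyldimethylsilyl)oxy]-3,7-dimethyl-8-oxo-10-(propan-2-yl)-14-oxa-15-azabicyclo[11.2.1]hexadeca-1(15),2,6-triene-13-carboxylate, epimers at C11/C13 | COC(=O)C12CC(=NO1)/C=C(\C)CC/C=C(/C)C(=O)C[C@H](C(C)C)C(O[Si](C)(C)C(C)(C)C)C2 | intermediate
17 | methyl (4E,8Z,12R)-13-[(tert-butyldimethylsilyl)oxy]-1-hydroxy-3-imino-5,9-dimethyl-10-oxo-12-(propan-2-yl)cyclotetradeca-4,8-diene-1-carboxylate | COC(=O)C1(O)CC(=N)/C=C(\C)CC/C=C(/C)C(=O)C[C@H](C(C)C)C(O[Si](C)(C)C(C)(C)C)C1 | intermediate (not isolated)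
18 | methyl (4E,8Z,12R)-13-[(tert-butyldimethylsilyl)oxy]-1-hydroxy-5,9-dimethyl-3,10-dioxo-12-(propan-2-yl)cyclotetradeca-4,8-diene-1-carboxylate, epimers at C1/C13 | COC(=O)C1(O)CC(=O)/C=C(\C)CC/C=C(/C)C(=O)C[C@H](C(C)C)C(O[Si](C)(C)C(C)(C)C)C1 | intermediate
19 | tertiary methanesulfonate of 18 | COC(=O)C1(OS(C)(=O)=O)CC(=O)/C=C(\C)CC/C=C(/C)C(=O)C[C@H](C(C)C)C(O[Si](C)(C)C(C)(C)C)C1 | intermediate (not isolated)
20 | methyl (1E,4E,8Z,12R)-13-[(tert-butyldimethylsilyl)oxy]-5,9-dimethyl-3,10-dioxo-12-(propan-2-yl)cyclotetradeca-1,4,8-triene-1-carboxylate, C13 epimers | COC(=O)/C1=C/C(=O)/C=C(\C)CC/C=C(/C)C(=O)C[C@H](C(C)C)C(O[Si](C)(C)C(C)(C)C)C1 | intermediate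
21 | methyl (1E,4E,8Z,12R)-13-hydroxy-5,9-dimethyl-3,10-dioxo-12-(propan-2-yl)cyclotetradeca-1,4,8-triene-1-carboxylate, C13 epimers | COC(=O)/C1=C/C(=O)/C=C(\C)CC/C=C(/C)C(=O)C[C@H](C(C)C)C(O)C1 | intermediate (not isolated)
22 | methyl sarcoate, methyl (1E,4E,8Z,12R)-5,9-dimethyl-3,10,13-trioxo-12-(propan-2-yl)cyclotetradeca-1,4,8-triene-1-carboxylate | COC(=O)/C1=C/C(=O)/C=C(\C)CC/C=C(/C)C(=O)C[C@H](C(C)C)C(=O)C1 | target

## Step count and risks

Total step count: 13.
Longest linear sequence: 12 (steps 1–3, then 5–13).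

The three steps most likely to fail:

**Step 5** (selective coupling at one aldehyde of the labile dialdehyde 6, which also carries whatever optical purity the commercial terpene has). The fallback keeps iodide 4 but replaces 6 by a mono-aldehyde whose C2 is already an ester, made from commercial L-valine-derived methyl (S)-2-hydroxy-3-methylbutanoate.
- Tf2O/2,6-lutidine gives methyl (2S)-3-methyl-2-(triflyloxy)butanoate F1.
- SN2 displacement with inversion by NaCH(CO2tBu)2 gives the triester F2.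
- TFA gives the malonic acid F3, which loses CO2 in hot toluene to (3R)-3-(methoxycarbonyl)-4-methylpentanoic acid F4.
- (COCl)2 gives the acid chloride F5, reduced with LiAlH(OtBu)3 at −78 °C to the aldehyde ester F6.
- CrCl2/NiCl2 coupling of F6 with 4 (again through 7) now meets a single aldehyde and gives the hydroxy ester F7, which closes with PPTS to the lactone F8.
- iBu2AlH at −78 °C reduces F8 to the lactol.

This fallback sets out from 4 and comes back to the route at 9.

**Step 10** (macrocyclisation; the risks are furoxan dimers, oligomers and side reactions of the oxidative chlorination). The fallback makes the same dipole by dehydration instead of oxidation.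
- Aldehyde 12 is oxidised (NaClO2, NaH2PO4, 2-methyl-2-butene) to the dienoic acid F9.
- Coupling with TBSONH2 (EDC·HCl) gives the O-silyl hydroxamate F10.
- Slow addition of F10 to Tf2O/Et3N in CH2Cl2 (−40 °C → rt, 1 mM) releases nitrile oxide 15 without chlorine or oxidant, and it cyclises as before.

This fallback sets out from 12 and comes back at 16.

**Step 12** (elimination of a tertiary α-hydroxy ester; risks are a sluggish mesylation, retro-aldol cleavage or the Z ester). The fallback avoids the hydroxy ketone altogether.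
- Isoxazoline 16 is treated with LiN(iPr)2 (3 equiv, THF, −78 → −20 °C). The C13 ketone is only stored as its enolate, C5–H is removed and the ring oxygen leaves from C4 (base-induced isoxazoline fragmentation), giving the α,β-unsaturated oxime F11.
- Oxime exchange with aqueous glyoxylic acid then gives the enone ester.

This fallback sets out from 16 and comes back at 20.

## Further compounds

F1 | step 5 | methyl (2S)-3-methyl-2-{[(trifluoromethyl)sulfonyl]oxy}butanoate | CC(C)[C@H](OS(=O)(=O)C(F)(F)F)C(=O)OC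
F2 | step 5 | 1,1-di-tert-butyl 2-methyl (2S)-3-methylbutane-1,1,2-tricarboxylate | CC(C)[C@@H](C(C(=O)OC(C)(C)C)C(=O)OC(C)(C)C)C(=O)OC
F3 | step 5 | 2-[(2S)-1-methoxy-3-methyl-1-oxobutan-2-yl]propanedioic acid | CC(C)[C@@H](C(C(=O)O)C(=O)O)C(=O)OC
F4 | step 5 | (3R)-3-(methoxycarbonyl)-4-methylpentanoic acid | CC(C)[C@@H](CC(=O)O)C(=O)OC
F5 | step 5 | methyl (2R)-2-(2-chloro-2-oxoethyl)-3-methylbutanoate | CC(C)[C@@H](CC(=O)Cl)C(=O)OC
F6 | step 5 | methyl (2R)-3-methyl-2-(2-oxoethyl)butanoate | CC(C)[C@@H](CC=O)C(=O)OC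
F7 | step 5 | methyl (2R,5Z,9E)-4,11-dihydroxy-5,9-dimethyl-2-(propan-2-yl)undeca-5,9-dienoate | COC(=O)[C@@H](C(C)C)CC(O)/C(C)=C\CC/C(C)=C/CO
F8 | step 5 | (3R)-5-[(2Z,6E)-8-hydroxy-6-methylocta-2,6-dien-2-yl]-3-(propan-2-yl)oxolan-2-one | CC(C)[C@H]1CC(OC1=O)/C(C)=C\CC/C(C)=C/CO
F9 | step 10 | (2E,6Z,10R)-11-[(tert-butyldimethylsilyl)oxy]-13-(methoxycarbonyl)-3,7-dimethyl-8-oxo-10-(propan-2-yl)tetradeca-2,6,13-trienoic acid | C=C(CC(O[Si](C)(C)C(C)(C)C)[C@@H](C(C)C)CC(=O)/C(C)=C\CC/C(C)=C/C(=O)O)C(=O)OC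
F10 | step 10 | methyl (5R,8Z,12E)-4-[(tert-butyldimethylsilyl)oxy]-14-{[(tert-butyldimethylsilyl)oxy]amino}-8,12-dimethyl-2-methylidene-7,14-dioxo-5-(propan-2-yl)tetradeca-8,12-dienoate | C=C(CC(O[Si](C)(C)C(C)(C)C)[C@@H](C(C)C)CC(=O)/C(C)=C\CC/C(C)=C/C(=O)NO[Si](C)(C)C(C)(C)C)C(=O)OC
F11 | step 12 | methyl (1E,4E,8Z,12R)-13-[(tert-butyldimethylsilyl)oxy]-3-(hydroxyimino)-5,9-dimethyl-10-oxo-12-(propan-2-yl)cyclotetradeca-1,4,8-triene-1-carboxylate | COC(=O)/C1=C/C(=NO)/C=C(\C)CC/C=C(/C)C(=O)C[C@H](C(C)C)C(O[Si](C)(C)C(C)(C)C)C1
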